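Everything rests on cutting benzenoid ring A away from an intact, fully substituted furan: the furan bond that becomes C7a–C3a acts as the alkene half of an arylketene. In a single light-then-heat operation a 2-furyl diazomethyl ketone and a 1-methoxyalkyne pass through Wolff shift, [2+2] addition, 4π opening, 6π closure and enolisation, which creates C7a–C7, C7–C6, C5–C4 and C4–C3a. The feature exploited is the contiguous C4-OH, C5-alkyl, C6-OMe, C7-H sequence on ring A, the natural substitution print of these two partners, so the ring-A oxygens never have to be told apart. The precursor is a 2-aryl-3-methoxycarbonyl-5-(diazoacetyl)furan whose only unsubstituted carbon is the β-position destined to be C3a.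

Key step: step 8

Remark: the target has no stereocentre, and the stereocentres of the cyclobutenone and cyclohexadienone intermediates of the key step are racemic and disappear on aromatisation. Dimethyl furan-2,4-dicarboxylate and TMPMgCl·LiCl are taken as catalogue items. Benzofuran numbering (O1, C2, C3, C3a, C4–C7, C7a) is used for the final ring system.

Step 1
Reactants: 1 4-bromoresorcinol (4-bromobenzene-1,3-diol)
Product: 2 2,4-bis(benzyloxy)-1-bromobenzene
Conditions: BnBr (2.3 equiv), K2CO3, DMF, 60 °C
Reagents that add atoms: benzyl bromide, BrCc1ccccc1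
Why: Double Williamson etherification of the two phenoxides with a benzylic halide should be clean, the aryl bromide being inert to carbonate, and benzyl is chosen because it withstands organozinc coupling, hydroxide, acid chloride formation, long-wave light, hydride and MnO2 and leaves at the end under neutral conditions.

Step 2
Reactants: 3 dimethyl furan-2,4-dicarboxylate; 2 2,4-bis(benzyloxy)-1-bromobenzene
Product: 6 dimethyl 5-[2,4-bis(benzyloxy)phenyl]furan-2,4-dicarboxylate, via furylmagnesium chloride 4 (not isolated), via furylzinc chloride 5 (not isolated)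
Conditions: 3, TMPMgCl·LiCl (1.1 equiv), THF, −40 °C; ZnCl2, −40 °C → rt; then 2, Pd(OAc)2 (2 mol %), SPhos (4 mol %), THF, 50 °C
Reagents that add atoms: TMPMgCl·LiCl, CC1(C)CCCC(C)(C)N1[Mg]Cl.[Li+].[Cl-] (MgCl of 4 only); ZnCl2, Cl[Zn]Cl (ZnCl of 5 only)
Why: Directed magnesiation followed by Negishi cross-coupling: the hindered amide base should remove C5–H, the only α-proton of the furan and the one acidified by O1 and the neighbouring ester, zinc tames the carbanion towards the esters, and a base-free coupling at 50 °C is preferred to carbonate- or pivalate-assisted C–H arylation because an ortho-benzyloxyarylpalladium bromide would under those conditions cyclise onto its own benzyl ring to a 6H-benzo[c]chromene.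

Step 3
Reactants: 6 dimethyl 5-[2,4-bis(benzyloxy)phenyl]furan-2,4-dicarboxylate
Product: 7 5-[2,4-bis(benzyloxy)phenyl]-4-(methoxycarbonyl)furan-2-carboxylic acid
Conditions: LiOH·H2O (1.05 equiv), THF/MeOH/H2O, 0 °C → rt; then 1 M HCl to pH 3
Reagents that add atoms: lithium hydroxide, [Li+].[OH-] (carboxyl oxygen)
Why: Chemoselective saponification with one equivalent of hydroxide should hit the unhindered α-ester at C2, because the C4 ester is a vinylogous carbonate (O1–C5=C4–C=O) screened by the ortho-substituted aryl group, which mirrors the known α-over-β order of alkaline hydrolysis in five-membered heteroarene 2,4-diesters.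

Step 4
Reactants: 7 5-[2,4-bis(benzyloxy)phenyl]-4-(methoxycarbonyl)furan-2-carboxylic acid
Product: 9 methyl 2-[2,4-bis(benzyloxy)phenyl]-5-(diazoacetyl)furan-3-carboxylate, via acid chloride 8 (not isolated)
Conditions: (COCl)2, cat. DMF, CH2Cl2, 0 °C → rt, evaporate; CH2N2 (ca. 4 equiv), Et2O/THF, 0 °C
Reagents that add atoms: oxalyl chloride, O=C(Cl)C(=O)Cl (chlorine of 8 only); diazomethane, C=[N+]=[N-]
Why: Acid chloride formation and C-acylation of diazomethane (the first half of the Arndt–Eistert sequence) is the standard entry to aryl diazomethyl ketones, the excess diazomethane consuming the HCl so that no chloromethyl ketone arises, and neither the ester nor the benzyl ethers react.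

Step 5
Reactants: 10 3-methylbutane-1,3-diol
Product: 11 4-iodo-2-methylbutan-2-ol
Conditions: I2, PPh3, imidazole, CH2Cl2, 0 °C → rt
Reagents that add atoms: iodine, II
Why: Appel-type iodination proceeds by SN2 displacement on an alkoxyphosphonium ion, which only the primary hydroxyl can undergo at this temperature, so the tertiary alcohol stays free.

Step 6
Reactants: 11 4-iodo-2-methylbutan-2-ol
Product: 12 triethyl[(4-iodo-2-methylbutan-2-yl)oxy]silane
Conditions: TESOTf, 2,6-lutidine, CH2Cl2, 0 °C
Reagents that add atoms: triethylsilyl trifluoromethanesulfonate, CC[Si](CC)(CC)OS(=O)(=O)C(F)(F)F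
Why: Silyl triflate silylation with a hindered pyridine base is the usual way to cap a tertiary alcohol, protection being needed because a free hydroxyl would lactonise onto the ketene of the key step, and triethylsilyl is chosen because on a tertiary carbinol it resists amide bases, heat and hydride yet still yields to fluoride at room temperature, which a bulkier silyl group would not.

Step 7
Reactants: 13 chloroacetaldehyde dimethyl acetal (2-chloro-1,1-dimethoxyethane); 12 triethyl[(4-iodo-2-methylbutan-2-yl)oxy]silane
Product: 15 triethyl[(6-methoxy-2-methylhex-5-yn-2-yl)oxy]silane, via lithium methoxyacetylide 14 (not isolated)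
Conditions: Et2NH, n-BuLi (3.2 equiv each), THF, 0 °C; 13, 0 °C → rt; then 12 (0.7 equiv), DMPU, −20 °C → rt; chromatography on Et3N-deactivated silica
Reagents that add atoms: n-butyllithium, [Li]CCCC (lithium of 14 only)
Why: Three equivalents of amide base strip methanol and HCl from the chloroacetal and deprotonate the resulting methoxyacetylene, and SN2 alkylation of the acetylide by an unhindered primary iodide in a dipolar cosolvent is the established one-pot synthesis of 1-alkoxyalk-1-ynes.

Step 8
Reactants: 9 methyl 2-[2,4-bis(benzyloxy)phenyl]-5-(diazoacetyl)furan-3-carboxylate; 15 triethyl[(6-methoxy-2-methylhex-5-yn-2-yl)oxy]silane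
Product: 20 methyl 2-[2,4-bis(benzyloxy)phenyl]-4-hydroxy-6-methoxy-5-[3-methyl-3-(triethylsilyloxy)butyl]benzofuran-3-carboxylate, via furylketene 16 (not isolated), via cyclobutenone 17 (not isolated), via dienylketene 18 (not isolated), via cyclohexadienone 19 (not isolated)
Conditions: 15 (1.3 equiv), hν (365 nm LED, Pyrex), degassed ClCH2CH2Cl, 0.02 M, 20 °C; then solvent change to toluene, 110 °C
Reagents that add atoms: none
Why: Light expels N2 from 9 while the furyl group migrates to the former diazo carbon (Wolff rearrangement, C7a–C7), ketene 16 adds to 15 in a [2+2] cycloaddition (C7–C6 and C5–C4) to give 17, and heat reversibly opens 17 by conrotatory 4π cleavage of the old C4–C7 bond to dienylketene 18. Ring A then closes by thermal disrotatory 6π electrocyclisation, the ketene carbon bonding to the free furan β-carbon (C4–C3a), and dienone 19 enolises irreversibly to the phenol, aided by the hydrogen bond to the C3 ester. The closest known reaction is the second-generation Danheiser benzannulation of aryl and heteroaryl diazomethyl ketones with alkoxy- and siloxyalkynes, which already covers benzofuran formation, so this is an application to a new molecule. No stereocentre remains, since those of 17 and 19 are lost on aromatisation, and only the isomer of 18 with the furyl group cis to the ketene arm can close while the other returns to 17. The orientation of the [2+2] step is secured by the polarisation of the ynol ether, whose alkyl-bearing carbon is nucleophilic and attacks the ketene carbonyl carbon, putting the side chain at C5 next to the new hydroxyl and OMe at C6, and the site of closure is unambiguous because the other neighbour of C7a is O1. Irradiation at 365 nm addresses the extended diazoketone chromophore and spares the benzyl aryl ethers, a methyl ynol ether cannot fragment by retro-ene loss of an alkene on heating, and the silyl ether blocks lactonisation of 18.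

Step 9
Reactants: 20 methyl 2-[2,4-bis(benzyloxy)phenyl]-4-hydroxy-6-methoxy-5-[3-methyl-3-(triethylsilyloxy)butyl]benzofuran-3-carboxylate
Product: 21 2-[2,4-bis(benzyloxy)phenyl]-3-(hydroxymethyl)-6-methoxy-5-[3-methyl-3-(triethylsilyloxy)butyl]benzofuran-4-ol
Conditions: i-Bu2AlH (4 equiv), CH2Cl2, −78 → 0 °C; aq. potassium sodium tartrate
Reagents that add atoms: none
Why: Hydride reduction of the aromatic ester to the primary alcohol, in which the first equivalent is spent on the phenol, silyl and benzyl ethers are inert, and low temperature plus a non-acidic tartrate work-up guard the easily ionised benzofuran-3-ylmethanol, which is carried on crude.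

Step 10
Reactants: 21 2-[2,4-bis(benzyloxy)phenyl]-3-(hydroxymethyl)-6-methoxy-5-[3-methyl-3-(triethylsilyloxy)butyl]benzofuran-4-ol
Product: 22 2-[2,4-bis(benzyloxy)phenyl]-4-hydroxy-6-methoxy-5-[3-methyl-3-(triethylsilyloxy)butyl]benzofuran-3-carbaldehyde
Conditions: activated MnO2 (15 equiv), CH2Cl2, rt
Reagents that add atoms: none
Why: MnO2 oxidation is selective for benzylic and heterobenzylic alcohols, stops at the aldehyde, is routinely compatible with hydroxybenzyl alcohols, and here delivers a vinylogous-ester-type aldehyde locked by a hydrogen bond to the C4 hydroxyl.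

Step 11
Reactants: 22 2-[2,4-bis(benzyloxy)phenyl]-4-hydroxy-6-methoxy-5-[3-methyl-3-(triethylsilyloxy)butyl]benzofuran-3-carbaldehyde
Product: 23 2-[2,4-bis(benzyloxy)phenyl]-4-hydroxy-5-(3-hydroxy-3-methylbutyl)-6-methoxybenzofuran-3-carbaldehyde
Conditions: Bu4NF (3 equiv), THF, rt; aqueous work-up
Reagents that add atoms: none
Why: Fluoride-driven desilylation relies on the strength of the Si–F bond, and its basic medium avoids the acid-induced ionisation of the tertiary carbinol that would close a 2,2-dimethylchroman onto the C4 phenol.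

Step 12
Reactants: 23 2-[2,4-bis(benzyloxy)phenyl]-4-hydroxy-5-(3-hydroxy-3-methylbutyl)-6-methoxybenzofuran-3-carbaldehyde
Product: 24 2-(2,4-dihydroxyphenyl)-4-hydroxy-5-(3-hydroxy-3-methylbutyl)-6-methoxybenzofuran-3-carbaldehyde (ebenfuran V)
Conditions: H2 (1 atm), 10 % Pd/C, EtOAc, rt, stopped at full conversion
Reagents that add atoms: none
Why: Catalytic hydrogenolysis cleaves the two aryl benzyl ethers rapidly at one atmosphere, whereas the formyl group, a vinylogous ester (O1–C2=C3–CH=O) chelated by the C4 hydroxyl, and the tetrasubstituted C2=C3 bond are poor substrates in a neutral aprotic solvent, so stopping at full conversion of 23 should give the target.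

Compound list
1 | 4-bromoresorcinol | Oc1ccc(Br)c(O)c1 | starting material
2 | 2,4-bis(benzyloxy)-1-bromobenzene | Brc1ccc(OCc2ccccc2)cc1OCc1ccccc1 | intermediate
3 | dimethyl furan-2,4-dicarboxylate | COC(=O)c1coc(C(=O)OC)c1 | starting material
4 | [3,5-bis(methoxycarbonyl)furan-2-yl]magnesium chloride (LiCl adduct) | COC(=O)c1cc(C(=O)OC)c([Mg]Cl)o1 | intermediate
5 | [3,5-bis(methoxycarbonyl)furan-2-yl]zinc chloride | COC(=O)c1cc(C(=O)OC)c([Zn]Cl)o1 | intermediate
6 | dimethyl 5-[2,4-bis(benzyloxy)phenyl]furan-2,4-dicarboxylate | COC(=O)c1cc(C(=O)OC)c(-c2ccc(OCc3ccccc3)cc2OCc2ccccc2)o1 | intermediate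
7 | 5-[2,4-bis(benzyloxy)phenyl]-4-(methoxycarbonyl)furan-2-carboxylic acid | OC(=O)c1cc(C(=O)OC)c(-c2ccc(OCc3ccccc3)cc2OCc2ccccc2)o1 | intermediate
8 | methyl 2-[2,4-bis(benzyloxy)phenyl]-5-(chlorocarbonyl)furan-3-carboxylate | ClC(=O)c1cc(C(=O)OC)c(-c2ccc(OCc3ccccc3)cc2OCc2ccccc2)o1 | intermediate
9 | methyl 2-[2,4-bis(benzyloxy)phenyl]-5-(diazoacetyl)furan-3-carboxylate | [N-]=[N+]=CC(=O)c1cc(C(=O)OC)c(-c2ccc(OCc3ccccc3)cc2OCc2ccccc2)o1 | intermediate
10 | 3-methylbutane-1,3-diol | CC(C)(O)CCO | starting material
11 | 4-iodo-2-methylbutan-2-ol | CC(C)(O)CCI | intermediate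
12 | triethyl[(4-iodo-2-methylbutan-2-yl)oxy]silane | CC[Si](CC)(CC)OC(C)(C)CCI | intermediate
13 | chloroacetaldehyde dimethyl acetal | COC(CCl)OC | starting material
14 | lithium methoxyacetylide | [Li]C#COC | intermediate
15 | triethyl[(6-methoxy-2-methylhex-5-yn-2-yl)oxy]silane | COC#CCCC(C)(C)O[Si](CC)(CC)CC | intermediate
16 | methyl 2-[2,4-bis(benzyloxy)phenyl]-5-(2-oxoethenyl)furan-3-carboxylate (furylketene) | O=C=Cc1cc(C(=O)OC)c(-c2ccc(OCc3ccccc3)cc2OCc2ccccc2)o1 | intermediate
17 | methyl 2-[2,4-bis(benzyloxy)phenyl]-5-{2-methoxy-3-[3-methyl-3-(triethylsilyloxy)butyl]-4-oxocyclobut-2-en-1-yl}furan-3-carboxylate (racemic) | COC1=C(CCC(C)(C)O[Si](CC)(CC)CC)C(=O)C1c1cc(C(=O)OC)c(-c2ccc(OCc3ccccc3)cc2OCc2ccccc2)o1 | intermediate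
18 | methyl 2-[2,4-bis(benzyloxy)phenyl]-5-[(1E)-2-methoxy-6-methyl-3-(oxomethylidene)-6-(triethylsilyloxy)hept-1-en-1-yl]furan-3-carboxylate (furyl cis to the ketene carbon) | O=C=C(CCC(C)(C)O[Si](CC)(CC)CC)/C(OC)=C\c1cc(C(=O)OC)c(-c2ccc(OCc3ccccc3)cc2OCc2ccccc2)o1 | intermediate
19 | methyl 2-[2,4-bis(benzyloxy)phenyl]-6-methoxy-5-[3-methyl-3-(triethylsilyloxy)butyl]-4-oxo-3a,4-dihydrobenzofuran-3-carboxylate (racemic keto tautomer of 20) | COC(=O)C1=C(c2ccc(OCc3ccccc3)cc2OCc2ccccc2)OC2=CC(OC)=C(CCC(C)(C)O[Si](CC)(CC)CC)C(=O)C12 | intermediate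
20 | methyl 2-[2,4-bis(benzyloxy)phenyl]-4-hydroxy-6-methoxy-5-[3-methyl-3-(triethylsilyloxy)butyl]benzofuran-3-carboxylate | COC(=O)c1c(-c2ccc(OCc3ccccc3)cc2OCc2ccccc2)oc2cc(OC)c(CCC(C)(C)O[Si](CC)(CC)CC)c(O)c12 | intermediate
21 | 2-[2,4-bis(benzyloxy)phenyl]-3-(hydroxymethyl)-6-methoxy-5-[3-methyl-3-(triethylsilyloxy)butyl]benzofuran-4-ol | OCc1c(-c2ccc(OCc3ccccc3)cc2OCc2ccccc2)oc2cc(OC)c(CCC(C)(C)O[Si](CC)(CC)CC)c(O)c12 | intermediate
22 | 2-[2,4-bis(benzyloxy)phenyl]-4-hydroxy-6-methoxy-5-[3-methyl-3-(triethylsilyloxy)butyl]benzofuran-3-carbaldehyde | O=Cc1c(-c2ccc(OCc3ccccc3)cc2OCc2ccccc2)oc2cc(OC)c(CCC(C)(C)O[Si](CC)(CC)CC)c(O)c12 | intermediate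
23 | 2-[2,4-bis(benzyloxy)phenyl]-4-hydroxy-5-(3-hydroxy-3-methylbutyl)-6-methoxybenzofuran-3-carbaldehyde | O=Cc1c(-c2ccc(OCc3ccccc3)cc2OCc2ccccc2)oc2cc(OC)c(CCC(C)(C)O)c(O)c12 | intermediate
24 | 2-(2,4-dihydroxyphenyl)-4-hydroxy-5-(3-hydroxy-3-methylbutyl)-6-methoxybenzofuran-3-carbaldehyde (ebenfuran V) | COc1cc2oc(-c3ccc(O)cc3O)c(C=O)c2c(O)c1CCC(C)(C)O | target

Total step count: 12. Longest linear sequence: 9 (steps 1–4 and 8–12). The alkyne branch (steps 5–7) joins at step 8.

Steps most likely to fail

Step 8. The arylfuran and the growing benzofuran chromophores may screen the light and slow the Wolff step. The ketene may also dimerise or be captured by the product phenol before it meets the alkyne. The fallback separates ketene generation from light.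
- It sets out from 9. A PhCO2Ag-catalysed Wolff rearrangement in aqueous dioxane with Et3N (Arndt–Eistert homologation) should give {5-[2,4-bis(benzyloxy)phenyl]-4-(methoxycarbonyl)furan-2-yl}acetic acid F1.
- Oxalyl chloride should turn F1 into methyl 2-[2,4-bis(benzyloxy)phenyl]-5-(2-chloro-2-oxoethyl)furan-3-carboxylate F2.
- Slow addition of Et3N to F2 and 15 in toluene generates ketene 16 by dehydrochlorination in the dark, at a low stationary concentration.
- The route is rejoined at cyclobutenone 17, which is now isolated and thermolysed on its own in toluene at 110 °C to 20.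

Step 2. Metalation may stray to C3–H between the two esters, the furylmagnesium species may attack an ester of a second molecule, or the hindered coupling may lose out to protodemetalation. The fallback avoids any furan carbanion.
- It sets out from 2. Bromine–lithium exchange (n-BuLi, THF, −78 °C), B(OiPr)3 and aqueous acid should give [2,4-bis(benzyloxy)phenyl]boronic acid F3.
- Suzuki–Miyaura coupling (Pd(PPh3)4, K3PO4, dioxane/H2O, 70 °C) with purchased methyl 4,5-dibromofuran-2-carboxylate F4 should occur at the more reactive α C5–Br bond. It should give methyl 5-[2,4-bis(benzyloxy)phenyl]-4-bromofuran-2-carboxylate F5.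
- Palladium-catalysed methoxycarbonylation of the remaining C4–Br bond (CO, MeOH, Et3N, Pd(OAc)2, dppf, DMF, 80 °C) comes back to the route at 6.

Step 9. The hindered, hydrogen-bonded and electronically deactivated ester may reduce sluggishly. The aluminium alkoxide of the electron-rich benzofuranylmethanol may ionise and be reduced further to the methyl level. The alcohol may also oligomerise on handling, or the phenol may suffer in the following oxidation. The fallback never passes through the alcohol oxidation level.
- It sets out from 20. Aminolysis with Me2AlN(OMe)Me (from AlMe3 and MeNH(OMe)·HCl, toluene, 60 °C) should give the Weinreb amide 2-[2,4-bis(benzyloxy)phenyl]-4-hydroxy-N,6-dimethoxy-N-methyl-5-[3-methyl-3-(triethylsilyloxy)butyl]benzofuran-3-carboxamide F6.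
- Reduction of F6 with LiAlH4 (THF, −20 °C) stops at the chelated tetrahedral adduct and releases the aldehyde on work-up.
- The route is rejoined at 22, so 21 and the MnO2 step are bypassed.

Further compounds
F1 | step 8 | {5-[2,4-bis(benzyloxy)phenyl]-4-(methoxycarbonyl)furan-2-yl}acetic acid | OC(=O)Cc1cc(C(=O)OC)c(-c2ccc(OCc3ccccc3)cc2OCc2ccccc2)o1
F2 | step 8 | methyl 2-[2,4-bis(benzyloxy)phenyl]-5-(2-chloro-2-oxoethyl)furan-3-carboxylate | ClC(=O)Cc1cc(C(=O)OC)c(-c2ccc(OCc3ccccc3)cc2OCc2ccccc2)o1
F3 | step 2 | [2,4-bis(benzyloxy)phenyl]boronic acid | OB(O)c1ccc(OCc2ccccc2)cc1OCc1ccccc1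
F4 | step 2 | methyl 4,5-dibromofuran-2-carboxylate (purchased) | COC(=O)c1cc(Br)c(Br)o1
F5 | step 2 | methyl 5-[2,4-bis(benzyloxy)phenyl]-4-bromofuran-2-carboxylate | COC(=O)c1cc(Br)c(-c2ccc(OCc3ccccc3)cc2OCc2ccccc2)o1
F6 | step 9 | 2-[2,4-bis(benzyloxy)phenyl]-4-hydroxy-N,6-dimethoxy-N-methyl-5-[3-methyl-3-(triethylsilyloxy)butyl]benzofuran-3-carboxamide | CON(C)C(=O)c1c(-c2ccc(OCc3ccccc3)cc2OCc2ccccc2)oc2cc(OC)c(CCC(C)(C)O[Si](CC)(CC)CC)c(O)c12
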